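**Plan**
- Retrosynthetic cuts (chromene numbering): first the C6–C(=O)Ph bond, then the pyran ring at O1–C2 and C4–C4a, and last the benzene ring at C7–C8 and C4a–C8a, which leaves an ethoxyvinylketene (from 3-ethoxycyclobutenone) and a prenyl-bearing siloxyalkyne.
- Enabling feature: in the ring C4a–C5–C6–C7–C8–C8a the oxygens sit on C5, C7 and C8a and the prenyl group on C8 lies between two of them. C7(O)–C8(prenyl)–C8a(O) is therefore a ketene carbonyl joined to an ynol ether, and C4a–C5(O)–C6 is C2–C3(OEt)–C4 of the cyclobutenone.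
- Forward: a Kowalski homologation gives the siloxyalkyne; the benzannulation builds the benzene ring first, with its three oxygens already distinct (OH at C7, OTIPS at C8a, OEt at C5).
- Then C7–OH is capped as its MOM ether, the C8a silyl ether is removed, the pyran ring is closed with 3-methylbut-2-enal at C4a, C6 is lithiated and benzoylated, and the ethyl and MOM ethers are removed.
- Stereochemistry: the target has no stereocentre and no stereogenic double bond, so nothing has to be set or preserved.

Key step: step 2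

Assumption: the target is achiral, so the request for a single enantiomer is met by the compound itself; the one chiral transient of the key step is racemic and loses its sp3 centre on ring opening.

**Step 1**
Reactants: 1 ethyl 4-methylpent-3-enoate
Product: 4 triisopropyl[(5-methylhex-4-en-1-yn-1-yl)oxy]silane, via lithium dibromoenolate 2 (not isolated), via lithium ynolate 3 (not isolated)
Conditions: CH2Br2, LiTMP, THF, −78 °C; LiHMDS; n-BuLi, −78 → 20 °C; TIPSCl, −78 → 0 °C
Reagents that add atoms: dibromomethane, BrCBr; chlorotriisopropylsilane, CC(C)[Si](Cl)(C(C)C)C(C)C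
Why: Kowalski ester homologation, in which dibromomethyllithium adds to the ester, the derived dibromoenolate undergoes Br/Li exchange and 1,2-shift to the ynolate, and the bulky silyl chloride traps the ynolate on oxygen to give the siloxyalkyne.

**Step 2**
Reactants: 4 triisopropyl[(5-methylhex-4-en-1-yn-1-yl)oxy]silane; 5 3-ethoxycyclobut-2-en-1-one
Product: 10 5-ethoxy-2-(3-methylbut-2-en-1-yl)-3-[(triisopropylsilyl)oxy]phenol, via ethoxyvinylketene 6 (not isolated), via vinylcyclobutenone 7 (not isolated), via dienylketene 8 (not isolated), via cyclohexadienone 9 (not isolated)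
Conditions: PhMe, 80 → 110 °C, sealed, Ar; 4 in slight excess
Reagents that add atoms: none
Why: Thermal conrotatory 4π opening of 5 should give vinylketene 6, whose C=C=O unit adds across the electron-rich triple bond of 4 in a [2+2] cycloaddition to give 7; a second 4π opening to dienylketene 8, 6π electrocyclisation to dienone 9 and enolisation then deliver phenol 10. The closest known reaction is the Danheiser benzannulation of cyclobutenones with siloxyalkynes to resorcinol monosilyl ethers, in which 3-oxygenated cyclobutenones are precedented though less common partners. The transient four-membered ring arises by ketene–alkyne [2+2] cycloaddition (C7–C8 and C4a–C8a bonds, chromene numbering), and the benzene ring closes by disrotatory 6π electrocyclisation of the dienylketene (C6–C7 bond) followed by tautomerisation. No stereocentre is created in the product, because the sp3 carbon of 7 becomes trigonal on ring opening. The step needs the regiochemistry of the [2+2] event, and the siloxy group secures it by polarising the alkyne so that its prenyl-bearing carbon bonds to the ketene carbonyl carbon, which places the prenyl group between OH and OTIPS; the slight excess of 4 limits O-acylation of the product phenol by 6.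

**Step 3**
Reactants: 10 5-ethoxy-2-(3-methylbut-2-en-1-yl)-3-[(triisopropylsilyl)oxy]phenol
Product: 11 triisopropyl[5-ethoxy-3-(methoxymethoxy)-2-(3-methylbut-2-en-1-yl)phenoxy]silane
Conditions: MOMCl, i-Pr2NEt, CH2Cl2, 0 °C → rt
Reagents that add atoms: chloromethyl methyl ether, COCCl
Why: Base-mediated O-alkylation of the only free phenol, under which the aryl silyl ether and the ethyl ether are inert; the MOM group is chosen because it later directs lithiation to C6.

**Step 4**
Reactants: 11 triisopropyl[5-ethoxy-3-(methoxymethoxy)-2-(3-methylbut-2-en-1-yl)phenoxy]silane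
Product: 12 5-ethoxy-3-(methoxymethoxy)-2-(3-methylbut-2-en-1-yl)phenol
Conditions: TBAF, THF, 0 °C; aq NH4Cl
Reagents that add atoms: none
Why: Fluoride-mediated desilylation of an aryl silyl ether, which leaves the MOM acetal, the ethyl ether and the alkene untouched and frees only the oxygen destined to become O1.

**Step 5**
Reactants: 12 5-ethoxy-3-(methoxymethoxy)-2-(3-methylbut-2-en-1-yl)phenol; 13 3-methylbut-2-enal
Product: 15 5-ethoxy-7-(methoxymethoxy)-2,2-dimethyl-8-(3-methylbut-2-en-1-yl)-2H-chromene, via ortho-quinone methide 14 (not isolated)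
Conditions: ethylenediamine diacetate (20 mol %), xylene, 140 °C, Dean–Stark
Reagents that add atoms: none
Why: Amine-salt-catalysed Knoevenagel-type condensation of the phenol ortho carbon with the enal gives quinone methide 14, which closes by oxa-6π electrocyclisation to the 2H-chromene; C4a is the only free ortho carbon because C8 carries the prenyl group and the C7 oxygen is capped, and an adduct at the para carbon C6 cannot cyclise and can revert.

**Step 6**
Reactants: 15 5-ethoxy-7-(methoxymethoxy)-2,2-dimethyl-8-(3-methylbut-2-en-1-yl)-2H-chromene; 16 N-methoxy-N-methylbenzamide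
Product: 19 [5-ethoxy-7-(methoxymethoxy)-2,2-dimethyl-8-(3-methylbut-2-en-1-yl)-2H-chromen-6-yl](phenyl)methanone, via aryllithium 17 (not isolated), via lithium hemiaminal alkoxide 18 (not isolated)
Conditions: n-BuLi, THF, 0 °C; then 16, −78 → 0 °C; aq NH4Cl
Reagents that add atoms: none
Why: Directed ortho-metalation followed by Weinreb ketone synthesis, in which the only ring hydrogen (C6–H, flanked by OMOM and OEt) is removed by MOM-coordinated n-BuLi and the aryllithium adds once to the amide because chelate 18 persists until the quench.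

**Step 7**
Reactants: 19 [5-ethoxy-7-(methoxymethoxy)-2,2-dimethyl-8-(3-methylbut-2-en-1-yl)-2H-chromen-6-yl](phenyl)methanone
Product: 20 [5-hydroxy-7-(methoxymethoxy)-2,2-dimethyl-8-(3-methylbut-2-en-1-yl)-2H-chromen-6-yl](phenyl)methanone
Conditions: EtSNa, DMF, 130 °C; aq NH4Cl
Reagents that add atoms: none
Why: SN2 dealkylation of an aryl alkyl ether by thiolate in a dipolar aprotic solvent, helped by the ortho benzoyl group that stabilises the departing phenoxide; the MOM acetal is not an SN2 substrate, and the prenyl group and the chromene tolerate the basic, non-acidic medium.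

**Step 8**
Reactants: 20 [5-hydroxy-7-(methoxymethoxy)-2,2-dimethyl-8-(3-methylbut-2-en-1-yl)-2H-chromen-6-yl](phenyl)methanone
Product: 21 [5,7-dihydroxy-2,2-dimethyl-8-(3-methylbut-2-en-1-yl)-2H-chromen-6-yl](phenyl)methanone
Conditions: 3 M aq HCl, MeOH, 40 °C
Reagents that add atoms: none
Why: Acid-catalysed acetal exchange removes the MOM group under mild conditions of the kind used for ortho-prenylphenols and 2,2-dimethylchromenes, with the benzoyl group lowering the basicity of the ring and its styrene-type alkene.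

**Compound list**
1 | ethyl 4-methylpent-3-enoate | CCOC(=O)CC=C(C)C | starting material
2 | lithium 1,1-dibromo-5-methylhexa-1,4-dien-2-olate | [Li+].[O-]C(CC=C(C)C)=C(Br)Br | intermediate (not isolated)
3 | lithium 5-methylhex-4-en-1-yn-1-olate | [Li+].[O-]C#CCC=C(C)C | intermediate (not isolated)
4 | triisopropyl[(5-methylhex-4-en-1-yn-1-yl)oxy]silane | CC(C)=CCC#CO[Si](C(C)C)(C(C)C)C(C)C | intermediate
5 | 3-ethoxycyclobut-2-en-1-one | CCOC1=CC(=O)C1 | starting material
6 | 3-ethoxybuta-1,3-dien-1-one | C=C(OCC)C=C=O | intermediate (not isolated)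
7 | 4-(1-ethoxyethenyl)-2-(3-methylbut-2-en-1-yl)-3-[(triisopropylsilyl)oxy]cyclobut-2-en-1-one (racemic) | O=C1C(CC=C(C)C)=C(O[Si](C(C)C)(C(C)C)C(C)C)C1C(=C)OCC | intermediate (not isolated)
8 | (3E)-5-ethoxy-2-(3-methylbut-2-en-1-yl)-3-[(triisopropylsilyl)oxy]hexa-1,3,5-trien-1-one | O=C=C(CC=C(C)C)/C(O[Si](C(C)C)(C(C)C)C(C)C)=C\C(OCC)=C | intermediate (not isolated)
9 | 5-ethoxy-2-(3-methylbut-2-en-1-yl)-3-[(triisopropylsilyl)oxy]cyclohexa-2,4-dien-1-one | O=C1CC(OCC)=CC(O[Si](C(C)C)(C(C)C)C(C)C)=C1CC=C(C)C | intermediate (not isolated)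
10 | 5-ethoxy-2-(3-methylbut-2-en-1-yl)-3-[(triisopropylsilyl)oxy]phenol | CC(C)=CCc1c(O)cc(OCC)cc1O[Si](C(C)C)(C(C)C)C(C)C | intermediate
11 | triisopropyl[5-ethoxy-3-(methoxymethoxy)-2-(3-methylbut-2-en-1-yl)phenoxy]silane | CC(C)=CCc1c(OCOC)cc(OCC)cc1O[Si](C(C)C)(C(C)C)C(C)C | intermediate
12 | 5-ethoxy-3-(methoxymethoxy)-2-(3-methylbut-2-en-1-yl)phenol | CC(C)=CCc1c(O)cc(OCC)cc1OCOC | intermediate
13 | 3-methylbut-2-enal | CC(C)=CC=O | starting material
14 | (6Z)-5-ethoxy-3-(methoxymethoxy)-2-(3-methylbut-2-en-1-yl)-6-(3-methylbut-2-en-1-ylidene)cyclohexa-2,4-dien-1-one | CC(C)=C/C=C1\C(=O)C(CC=C(C)C)=C(OCOC)C=C1OCC | intermediate (not isolated)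
15 | 5-ethoxy-7-(methoxymethoxy)-2,2-dimethyl-8-(3-methylbut-2-en-1-yl)-2H-chromene | CC(C)=CCc1c(OCOC)cc(OCC)c2c1OC(C)(C)C=C2 | intermediate
16 | N-methoxy-N-methylbenzamide | CON(C)C(=O)c1ccccc1 | starting material
17 | [5-ethoxy-7-(methoxymethoxy)-2,2-dimethyl-8-(3-methylbut-2-en-1-yl)-2H-chromen-6-yl]lithium | CC(C)=CCc1c(OCOC)c([Li])c(OCC)c2c1OC(C)(C)C=C2 | intermediate (not isolated)
18 | lithium [5-ethoxy-7-(methoxymethoxy)-2,2-dimethyl-8-(3-methylbut-2-en-1-yl)-2H-chromen-6-yl][methoxy(methyl)amino](phenyl)methanolate (racemic) | [Li+].[O-]C(N(C)OC)(c1ccccc1)c1c(OCOC)c(CC=C(C)C)c2OC(C)(C)C=Cc2c1OCC | intermediate (not isolated)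
19 | [5-ethoxy-7-(methoxymethoxy)-2,2-dimethyl-8-(3-methylbut-2-en-1-yl)-2H-chromen-6-yl](phenyl)methanone | CC(C)=CCc1c(OCOC)c(C(=O)c2ccccc2)c(OCC)c2c1OC(C)(C)C=C2 | intermediate
20 | [5-hydroxy-7-(methoxymethoxy)-2,2-dimethyl-8-(3-methylbut-2-en-1-yl)-2H-chromen-6-yl](phenyl)methanone | CC(C)=CCc1c(OCOC)c(C(=O)c2ccccc2)c(O)c2c1OC(C)(C)C=C2 | intermediate
21 | [5,7-dihydroxy-2,2-dimethyl-8-(3-methylbut-2-en-1-yl)-2H-chromen-6-yl](phenyl)methanone | CC(C)=CCc1c(O)c(C(=O)c2ccccc2)c(O)c2c1OC(C)(C)C=C2 | target

Total step count: 8. Longest linear sequence: 8 steps (1 → 21); compounds 5, 13 and 16 enter as purchased materials.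

**Steps most likely to fail**

Step 2. The vinylogous-ester stabilisation of 5 may slow its ring opening, so that 4 is lost to oligomerisation or the phenol is acylated by the ketene before the cascade finishes. The fallback sets out from 4 and generates the same ketene 6 at ambient temperature by photochemical Wolff rearrangement, the diazo-ketone variant of this benzannulation. Ethyl vinyl ether would be lithiated (t-BuLi, THF, −78 → 0 °C) to (1-ethoxyethenyl)lithium F1 and acylated with N-methoxy-N-methylacetamide to 3-ethoxybut-3-en-2-one F2. Detrifluoroacetylative diazo transfer (LiHMDS, CF3CO2CH2CF3, −78 °C, to 5-ethoxy-1,1,1-trifluorohex-5-ene-2,4-dione F3; then MsN3, Et3N, H2O, MeCN) would give 1-diazo-3-ethoxybut-3-en-2-one F4. Irradiation of F4 with 4 (300 nm, ClCH2CH2Cl, rt) and then warming to 80 °C should lead through 6, 7, 8 and 9 and rejoin the route at phenol 10.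

Step 7. SN2 attack at the ethyl carbon may be sluggish because the doubly ortho-substituted benzoyl group is twisted out of conjugation, and prolonged heating could isomerise the prenyl alkene or erode the chromene. The fallback sets out from 15 and uses a formyl group, which stays coplanar with the ring, as the activating group before the phenyl ring is attached. Aryllithium 17 (from 15 as in step 6) would be quenched with DMF to give 5-ethoxy-7-(methoxymethoxy)-2,2-dimethyl-8-(3-methylbut-2-en-1-yl)-2H-chromene-6-carbaldehyde F5. EtSNa in DMF at about 100 °C should then give 5-hydroxy-7-(methoxymethoxy)-2,2-dimethyl-8-(3-methylbut-2-en-1-yl)-2H-chromene-6-carbaldehyde F6. Excess PhMgBr (THF, 0 °C) would add to give 6-[hydroxy(phenyl)methyl]-7-(methoxymethoxy)-2,2-dimethyl-8-(3-methylbut-2-en-1-yl)-2H-chromen-5-ol F7, and MnO2 (CH2Cl2, rt) would oxidise the benzylic alcohol, rejoining the route at ketone 20.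

Step 5. The enal may be attacked by the para carbon C6 of the very electron-rich phenol, or may self-condense, in place of ortho attack at C4a. The fallback sets out from 12 and makes the ortho selectivity intramolecular. O-Alkylation with 3-chloro-3-methylbut-1-yne (cat. CuCl2·2H2O, DBU, MeCN, 0 °C) would give 5-ethoxy-1-(methoxymethoxy)-2-(3-methylbut-2-en-1-yl)-3-[(2-methylbut-3-yn-2-yl)oxy]benzene F8. Heating in xylene at 140 °C should trigger the aromatic propargyl Claisen rearrangement to the free ortho carbon and a 1,5-hydrogen shift that funnels into quinone methide 14, rejoining the route at chromene 15.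

**Further compounds**
F1 | step 2 | (1-ethoxyethenyl)lithium | [Li]C(=C)OCC
F2 | step 2 | 3-ethoxybut-3-en-2-one | C=C(OCC)C(C)=O
F3 | step 2 | 5-ethoxy-1,1,1-trifluorohex-5-ene-2,4-dione | C=C(OCC)C(=O)CC(=O)C(F)(F)F
F4 | step 2 | 1-diazo-3-ethoxybut-3-en-2-one | C=C(OCC)C(=O)C=[N+]=[N-]
F5 | step 7 | 5-ethoxy-7-(methoxymethoxy)-2,2-dimethyl-8-(3-methylbut-2-en-1-yl)-2H-chromene-6-carbaldehyde | CC(C)=CCc1c(OCOC)c(C=O)c(OCC)c2c1OC(C)(C)C=C2
F6 | step 7 | 5-hydroxy-7-(methoxymethoxy)-2,2-dimethyl-8-(3-methylbut-2-en-1-yl)-2H-chromene-6-carbaldehyde | CC(C)=CCc1c(OCOC)c(C=O)c(O)c2c1OC(C)(C)C=C2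
F7 | step 7 | 6-[hydroxy(phenyl)methyl]-7-(methoxymethoxy)-2,2-dimethyl-8-(3-methylbut-2-en-1-yl)-2H-chromen-5-ol (racemic) | CC(C)=CCc1c(OCOC)c(C(O)c2ccccc2)c(O)c2c1OC(C)(C)C=C2
F8 | step 5 | 5-ethoxy-1-(methoxymethoxy)-2-(3-methylbut-2-en-1-yl)-3-[(2-methylbut-3-yn-2-yl)oxy]benzene | CC(C)=CCc1c(OC(C)(C)C#C)cc(OCC)cc1OCOC
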